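**Plan**
- Retrosynthesis: the tetrahydrofuran is opened at O1–C2, then cut at C2–C3 (aldol) and at C4–CH2 (enolate alkylation by a benzylic bromide). The dihydrobenzofuran is opened at O1'–C2'. The open chain is cut at C2'–C3' (auxiliary alkylation) and at C3a'–C3' (ortho-lithiation, ethylene oxide).
- Forward: central arene → arylacetyl imide → C2'–C3' bond → anodic closure of the dihydrobenzofuran ring (O1'–C2') → benzylic bromide → C4–CH2 bond → butyrolactone → C2–C3 aldol → tetrahydrofuran ring (O1–C2) → desilylation.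
- Enabling feature: C2' is benzylic to the 4-hydroxy-3-methoxyphenyl ring and lies five atoms from the phenolic oxygen on C7a'. Two-electron oxidation of that phenol therefore turns C2' into the electrophilic carbon of a para-quinone methide within reach of the C7a' oxygen.
- Stereochemistry: C3' (R) and C4 (S) come from the two enantiomers of 4-benzyl-oxazolidin-2-one. C2' (S) is relayed from C3' in the trans ring closure, C3 (S) from C4 in the trans aldol on the lactone, and C2 (R) from C3 in the trans tetrahydrofuran closure.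

Key step: step 14

Remark on names: unprimed locants refer to the tetrahydrofuran (O1, C2 aryl, C3 CH2OH, C4 CH2Ar, C5) and primed locants to the dihydrobenzofuran; MOM = methoxymethyl, TBS = tert-butyl(dimethyl)silyl, TIPS = tri(propan-2-yl)silyl; ArA = 4-[(TBS-oxy)methyl]-2-methoxy-6-(MOM-oxy)phenyl; BF = (2S,3R)-4-methoxy-2-[3-methoxy-4-(TIPS-oxy)phenyl]-3-[(TIPS-oxy)methyl]-2,3-dihydro-1-benzofuran-6-yl.

**Route**

Step 1
Reactants: 1 methyl 3-hydroxy-5-methoxybenzoate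
Product: 2 methyl 3-methoxy-5-(MOM-oxy)benzoate
Conditions: MOMCl, i-Pr2NEt, CH2Cl2, 0 °C to rt
Reagents that add atoms: chloromethyl methyl ether, COCCl
Why: O-alkylation of the phenol by the α-chloro ether (Williamson type) installs the acetal that later directs ortho-metalation.

Step 2
Reactants: 2 methyl 3-methoxy-5-(MOM-oxy)benzoate
Product: 3 [3-methoxy-5-(MOM-oxy)phenyl]methanol
Conditions: LiAlH4, THF, 0 °C
Reagents that add atoms: none
Why: Hydride reduction of the ester to the benzylic alcohol should leave the acetal untouched.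

Step 3
Reactants: 3 [3-methoxy-5-(MOM-oxy)phenyl]methanol
Product: 4 tert-butyl{[3-methoxy-5-(MOM-oxy)phenyl]methoxy}dimethylsilane
Conditions: t-BuMe2SiCl, imidazole, DMF, rt
Reagents that add atoms: tert-butyl(chloro)dimethylsilane, CC(C)(C)[Si](C)(C)Cl
Why: Imidazole-mediated silylation masks the alcohol against n-BuLi and leaves a handle that acid can later remove in the presence of TIPS ethers.

Step 4
Reactants: 4 tert-butyl{[3-methoxy-5-(MOM-oxy)phenyl]methoxy}dimethylsilane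
Product: 6 2-(ArA)ethan-1-ol, via aryllithium 5 (not isolated)
Conditions: n-BuLi, THF, 0 °C; then ethylene oxide (excess), 0 °C to rt
Reagents that add atoms: ethylene oxide, C1CO1
Why: Directed ortho-metalation removes the proton flanked by the MOM-oxy and methoxy groups (the doubly activated site), and the aryllithium opens the epoxide by SN2.

Step 5
Reactants: 6 2-(ArA)ethan-1-ol
Product: 7 (ArA)acetic acid
Conditions: TEMPO (cat.), PhI(OAc)2, MeCN/pH 7 buffer, rt
Reagents that add atoms: water, O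
Why: Oxoammonium (TEMPO) oxidation takes the primary alcohol through the aldehyde hydrate to the acid under near-neutral conditions that should spare the MOM and TBS ethers.

Step 6
Reactants: 7 (ArA)acetic acid; 8 (4R)-4-benzyl-1,3-oxazolidin-2-one
Product: 10 (4R)-4-benzyl-3-[(ArA)acetyl]-1,3-oxazolidin-2-one, via mixed anhydride 9 (not isolated)
Conditions: t-BuCOCl, Et3N, THF, −20 °C; then 8, LiCl, −20 °C to rt
Reagents that add atoms: none
Why: N-acylation of the oxazolidinone through the mixed pivalic anhydride is the standard way to load an Evans auxiliary onto a carboxylic acid.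

Step 7
Reactants: 11 vanillin (4-hydroxy-3-methoxybenzaldehyde)
Product: 12 3-methoxy-4-(MOM-oxy)benzaldehyde
Conditions: MOMCl, i-Pr2NEt, CH2Cl2, 0 °C to rt
Reagents that add atoms: chloromethyl methyl ether, COCCl
Why: O-alkylation of the phenol gives the same acetal mask as on the central ring, so that both can be removed in one operation later.

Step 8
Reactants: 12 3-methoxy-4-(MOM-oxy)benzaldehyde
Product: 13 [3-methoxy-4-(MOM-oxy)phenyl]methanol
Conditions: NaBH4, MeOH, 0 °C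
Reagents that add atoms: none
Why: Borohydride reduction of an aryl aldehyde to the benzylic alcohol.

Step 9
Reactants: 13 [3-methoxy-4-(MOM-oxy)phenyl]methanol
Product: 14 4-(bromomethyl)-2-methoxy-1-(MOM-oxy)benzene
Conditions: CBr4, PPh3, CH2Cl2, 0 °C; used at once
Reagents that add atoms: tetrabromomethane, BrC(Br)(Br)Br
Why: Appel bromination is neutral, so the acetal should survive; the activated benzylic bromide is taken on without storage.

Step 10
Reactants: 10 (4R)-4-benzyl-3-[(ArA)acetyl]-1,3-oxazolidin-2-one; 14 4-(bromomethyl)-2-methoxy-1-(MOM-oxy)benzene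
Product: 16 (4R)-4-benzyl-3-{(2R)-2-(ArA)-3-[3-methoxy-4-(MOM-oxy)phenyl]propanoyl}-1,3-oxazolidin-2-one, via sodium enolate 15 (not isolated)
Conditions: NaN(SiMe3)2, THF, −78 °C; then 14, −78 to −40 °C
Reagents that add atoms: none
Why: Evans alkylation: the chelated sodium Z-enolate is attacked on the face opposite the benzyl group of the auxiliary, which forms the C2'–C3' bond and sets C3' (R).

Step 11
Reactants: 16 (4R)-4-benzyl-3-{(2R)-2-(ArA)-3-[3-methoxy-4-(MOM-oxy)phenyl]propanoyl}-1,3-oxazolidin-2-one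
Product: 17 (2R)-2-(ArA)-3-[3-methoxy-4-(MOM-oxy)phenyl]propan-1-ol
Conditions: LiBH4, MeOH (1 equiv), THF, 0 °C
Reagents that add atoms: none
Why: Reductive cleavage of the imide releases the primary alcohol and the auxiliary without epimerising the α-aryl centre.

Step 12
Reactants: 17 (2R)-2-(ArA)-3-[3-methoxy-4-(MOM-oxy)phenyl]propan-1-ol
Product: 18 {[(2R)-2-(ArA)-3-[3-methoxy-4-(MOM-oxy)phenyl]propyl]oxy}tri(propan-2-yl)silane
Conditions: i-Pr3SiCl, imidazole, DMF, rt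
Reagents that add atoms: chlorotri(propan-2-yl)silane, CC(C)[Si](Cl)(C(C)C)C(C)C
Why: Silylation gives a hindered ether that should outlast the later acid removal of the TBS group.

Step 13
Reactants: 18 {[(2R)-2-(ArA)-3-[3-methoxy-4-(MOM-oxy)phenyl]propyl]oxy}tri(propan-2-yl)silane
Product: 20 5-[(TBS-oxy)methyl]-2-[(2R)-1-(4-hydroxy-3-methoxyphenyl)-3-(TIPS-oxy)propan-2-yl]-3-methoxyphenol, via bis(trimethylsilyl) ether 19 (not isolated)
Conditions: Me3SiOTf, 2,2′-bipyridyl, MeCN, 0 °C to rt; then H2O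
Reagents that add atoms: none
Why: The silyl triflate buffered by 2,2′-bipyridyl converts aryl MOM acetals into aryl trimethylsilyl ethers without free acid, and water then frees both phenols while the alkyl TBS and TIPS ethers should remain.

Step 14
Reactants: 20 5-[(TBS-oxy)methyl]-2-[(2R)-1-(4-hydroxy-3-methoxyphenyl)-3-(TIPS-oxy)propan-2-yl]-3-methoxyphenol
Product: 22 4-{(2S,3R)-6-[(TBS-oxy)methyl]-4-methoxy-3-[(TIPS-oxy)methyl]-2,3-dihydro-1-benzofuran-2-yl}-2-methoxyphenol, via quinone methide 21 (not isolated)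
Conditions: undivided cell, graphite anode, Pt cathode, constant current (about 2 mA cm−2, 2.1 F mol−1), Bu4NBF4 (0.1 M), 2,6-lutidine (3 equiv), CH2Cl2/(CF3)2CHOH 4:1, 0 °C
Reagents that add atoms: none
Why: Two-electron, two-proton anodic oxidation of the 4-alkyl-2-methoxyphenol gives a phenoxonium ion that 2,6-lutidine deprotonates at the benzylic CH2 to the para-quinone methide 21, the non-nucleophilic fluoroalcohol keeping solvent from adding. The C7a' phenol then adds to the methide carbon in a 5-exo-trig oxa-1,6-addition (ring atoms O1', C2', C3', C3a', C7a') driven by rearomatisation; this is the quinone methide/phenol closure that forms phenylcoumarans and flavans when the methide is generated with DDQ or Ag2O, here with the anode as the oxidant. The new C2' centre is controlled by C3': in the envelope transition state the quinonoid ring takes the face anti to the CH2O-TIPS group, so the 2,3-trans (2S,3R) ring, also the more stable isomer, should result. The step needs oxidation of the guaiacyl phenol in preference to the central phenol, which the para-alkyl, ortho-methoxy substitution secures through a lower oxidation potential than that of the meta-oxygenated ring. A second oxidation of the product is limited by passing only slightly more than 2 F mol−1 at low current density, and the silyl ethers should be inert at this potential.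

Step 15
Reactants: 22 4-{(2S,3R)-6-[(TBS-oxy)methyl]-4-methoxy-3-[(TIPS-oxy)methyl]-2,3-dihydro-1-benzofuran-2-yl}-2-methoxyphenol
Product: 23 tert-butyl[(BF)methoxy]dimethylsilane
Conditions: i-Pr3SiCl, imidazole, DMF, rt
Reagents that add atoms: chlorotri(propan-2-yl)silane, CC(C)[Si](Cl)(C(C)C)C(C)C
Why: Silylation removes the acidic phenol proton before the enolate steps and gives an aryl ether that tolerates the acid, base and hydride conditions ahead.

Step 16
Reactants: 23 tert-butyl[(BF)methoxy]dimethylsilane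
Product: 24 (BF)methanol
Conditions: PPTS (cat.), MeOH, rt
Reagents that add atoms: none
Why: Acid-catalysed methanolysis removes a primary TBS ether far faster than the hindered alkyl TIPS and the aryl TIPS ethers.

Step 17
Reactants: 24 (BF)methanol
Product: 25 (2S,3R)-6-(bromomethyl)-4-methoxy-2-[3-methoxy-4-(TIPS-oxy)phenyl]-3-[(TIPS-oxy)methyl]-2,3-dihydro-1-benzofuran
Conditions: CBr4, PPh3, CH2Cl2, 0 °C
Reagents that add atoms: tetrabromomethane, BrC(Br)(Br)Br
Why: Appel bromination turns the benzylic alcohol into the electrophile under neutral conditions that silyl ethers tolerate.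

Step 18
Reactants: 26 4-tert-butoxy-4-oxobutanoic acid; 27 (4S)-4-benzyl-1,3-oxazolidin-2-one
Product: 29 tert-butyl 4-[(4S)-4-benzyl-2-oxo-1,3-oxazolidin-3-yl]-4-oxobutanoate, via mixed anhydride 28 (not isolated)
Conditions: t-BuCOCl, Et3N, THF, −20 °C; then 27, LiCl, −20 °C to rt
Reagents that add atoms: none
Why: Mixed-anhydride N-acylation as in step 6 gives the succinate imide that carries both the auxiliary and the future lactone carbonyl.

Step 19
Reactants: 29 tert-butyl 4-[(4S)-4-benzyl-2-oxo-1,3-oxazolidin-3-yl]-4-oxobutanoate; 25 (2S,3R)-6-(bromomethyl)-4-methoxy-2-[3-methoxy-4-(TIPS-oxy)phenyl]-3-[(TIPS-oxy)methyl]-2,3-dihydro-1-benzofuran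
Product: 31 tert-butyl (3S)-4-[(4S)-4-benzyl-2-oxo-1,3-oxazolidin-3-yl]-3-[(BF)methyl]-4-oxobutanoate, via sodium enolate 30 (not isolated)
Conditions: NaN(SiMe3)2, THF, −78 °C (29 in excess); then 25, −78 to −30 °C
Reagents that add atoms: none
Why: Evans alkylation of the imide (deprotonated selectively over the tert-butyl ester) on the face opposite the auxiliary benzyl group forms the C4–CH2 bond and sets C4 (S).

Step 20
Reactants: 31 tert-butyl (3S)-4-[(4S)-4-benzyl-2-oxo-1,3-oxazolidin-3-yl]-3-[(BF)methyl]-4-oxobutanoate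
Product: 33 (4S)-4-[(BF)methyl]oxolan-2-one, via hydroxy ester 32 (not isolated)
Conditions: LiBH4, MeOH (1 equiv), THF, 0 °C; work-up; then CF3CO2H, CH2Cl2, 0 °C
Reagents that add atoms: none
Why: The imide is reduced chemoselectively in the presence of the tert-butyl ester, and acid then cleaves that ester and closes the γ-lactone without touching the stereocentre.

Step 21
Reactants: 34 isovanillin (3-hydroxy-4-methoxybenzaldehyde)
Product: 35 4-methoxy-3-(TIPS-oxy)benzaldehyde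
Conditions: i-Pr3SiCl, imidazole, DMF, rt
Reagents that add atoms: chlorotri(propan-2-yl)silane, CC(C)[Si](Cl)(C(C)C)C(C)C
Why: Phenol silylation makes the aldehyde compatible with the enolate and leaves a group that fluoride removes at the end.

Step 22
Reactants: 33 (4S)-4-[(BF)methyl]oxolan-2-one; 35 4-methoxy-3-(TIPS-oxy)benzaldehyde
Product: 37 (3R,4S)-3-{hydroxy[4-methoxy-3-(TIPS-oxy)phenyl]methyl}-4-[(BF)methyl]oxolan-2-one as both carbinol epimers, via lithium enolate 36 (not isolated)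
Conditions: LiN(i-Pr)2, THF, −78 °C; then 35, −78 °C; quench cold
Reagents that add atoms: none
Why: Aldol addition of the lactone enolate forms the C2–C3 bond anti to the C4 arylmethyl group, which sets C3 (S in the target) trans; the carbinol centre is not controlled and is erased in step 24.

Step 23
Reactants: 37 (3R,4S)-3-{hydroxy[4-methoxy-3-(TIPS-oxy)phenyl]methyl}-4-[(BF)methyl]oxolan-2-one
Product: 38 (2S,3S)-2-{hydroxy[4-methoxy-3-(TIPS-oxy)phenyl]methyl}-3-[(BF)methyl]butane-1,4-diol as both carbinol epimers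
Conditions: LiAlH4, THF, 0 °C
Reagents that add atoms: none
Why: Hydride reduction opens the lactone to the triol; TIPS ethers should survive at 0 °C.

Step 24
Reactants: 38 (2S,3S)-2-{hydroxy[4-methoxy-3-(TIPS-oxy)phenyl]methyl}-3-[(BF)methyl]butane-1,4-diol
Product: 39 {(2R,3S,4S)-4-[(BF)methyl]-2-[4-methoxy-3-(TIPS-oxy)phenyl]oxolan-3-yl}methanol
Conditions: camphorsulfonic acid (cat.), CH2Cl2, −20 to 0 °C; quench with Et3N at full conversion
Reagents that add atoms: none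
Why: Acid-catalysed SN1 etherification: both carbinol epimers ionise to the same para-methoxybenzylic cation, the C4 hydroxymethyl oxygen closes the five-membered ring (the other hydroxyl could only form an oxetane), and the aryl group should settle trans to the C3 hydroxymethyl group, setting C2 (R).

Step 25
Reactants: 39 {(2R,3S,4S)-4-[(BF)methyl]-2-[4-methoxy-3-(TIPS-oxy)phenyl]oxolan-3-yl}methanol
Product: 40 4-[(2S,3R)-3-(hydroxymethyl)-6-{[(3S,4S,5R)-4-(hydroxymethyl)-5-(3-hydroxy-4-methoxyphenyl)oxolan-3-yl]methyl}-4-methoxy-2,3-dihydro-1-benzofuran-2-yl]-2-methoxyphenol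
Conditions: Bu4NF, AcOH, THF, 0 °C to rt
Reagents that add atoms: none
Why: Fluoride cleaves the two aryl and one alkyl TIPS ethers, and the acetic acid buffer should keep the phenoxides from opening the dihydrobenzofuran.

**Compound list**

1 | methyl 3-hydroxy-5-methoxybenzoate | COC(=O)c1cc(O)cc(OC)c1 | starting material
2 | methyl 3-methoxy-5-(methoxymethoxy)benzoate | COCOc1cc(OC)cc(C(=O)OC)c1 | intermediate
3 | [3-methoxy-5-(methoxymethoxy)phenyl]methanol | COCOc1cc(OC)cc(CO)c1 | intermediate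
4 | tert-butyl{[3-methoxy-5-(methoxymethoxy)phenyl]methoxy}dimethylsilane | COCOc1cc(OC)cc(CO[Si](C)(C)C(C)(C)C)c1 | intermediate
5 | {4-[(TBS-oxy)methyl]-2-methoxy-6-(methoxymethoxy)phenyl}lithium | [Li]c1c(OC)cc(CO[Si](C)(C)C(C)(C)C)cc1OCOC | intermediate
6 | 2-{4-[(TBS-oxy)methyl]-2-methoxy-6-(methoxymethoxy)phenyl}ethan-1-ol | OCCc1c(OC)cc(CO[Si](C)(C)C(C)(C)C)cc1OCOC | intermediate
7 | {4-[(TBS-oxy)methyl]-2-methoxy-6-(methoxymethoxy)phenyl}acetic acid | OC(=O)Cc1c(OC)cc(CO[Si](C)(C)C(C)(C)C)cc1OCOC | intermediate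
8 | (4R)-4-benzyl-1,3-oxazolidin-2-one | O=C1OC[C@@H](Cc2ccccc2)N1 | starting material
9 | mixed anhydride of acid 7 and 2,2-dimethylpropanoic acid | CC(C)(C)C(=O)OC(=O)Cc1c(OC)cc(CO[Si](C)(C)C(C)(C)C)cc1OCOC | intermediate
10 | (4R)-4-benzyl-3-({4-[(TBS-oxy)methyl]-2-methoxy-6-(methoxymethoxy)phenyl}acetyl)-1,3-oxazolidin-2-one | O=C(Cc1c(OC)cc(CO[Si](C)(C)C(C)(C)C)cc1OCOC)N1C(=O)OC[C@H]1Cc1ccccc1 | intermediate
11 | vanillin (4-hydroxy-3-methoxybenzaldehyde) | COc1cc(C=O)ccc1O | starting material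
12 | 3-methoxy-4-(methoxymethoxy)benzaldehyde | COCOc1ccc(C=O)cc1OC | intermediate
13 | [3-methoxy-4-(methoxymethoxy)phenyl]methanol | COCOc1ccc(CO)cc1OC | intermediate
14 | 4-(bromomethyl)-2-methoxy-1-(methoxymethoxy)benzene | COCOc1ccc(CBr)cc1OC | intermediate
15 | sodium (Z)-enolate of imide 10 | [Na]O/C(=C\c1c(OC)cc(CO[Si](C)(C)C(C)(C)C)cc1OCOC)N1C(=O)OC[C@H]1Cc1ccccc1 | intermediate
16 | (4R)-4-benzyl-3-{(2R)-2-{4-[(TBS-oxy)methyl]-2-methoxy-6-(methoxymethoxy)phenyl}-3-[3-methoxy-4-(methoxymethoxy)phenyl]propanoyl}-1,3-oxazolidin-2-one | COCOc1cc(CO[Si](C)(C)C(C)(C)C)cc(OC)c1[C@H](C(=O)N1C(=O)OC[C@H]1Cc1ccccc1)Cc1ccc(OCOC)c(OC)c1 | intermediate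
17 | (2R)-2-{4-[(TBS-oxy)methyl]-2-methoxy-6-(methoxymethoxy)phenyl}-3-[3-methoxy-4-(methoxymethoxy)phenyl]propan-1-ol | COCOc1cc(CO[Si](C)(C)C(C)(C)C)cc(OC)c1[C@H](CO)Cc1ccc(OCOC)c(OC)c1 | intermediate
18 | TIPS ether of alcohol 17 | COCOc1cc(CO[Si](C)(C)C(C)(C)C)cc(OC)c1[C@H](CO[Si](C(C)C)(C(C)C)C(C)C)Cc1ccc(OCOC)c(OC)c1 | intermediate
19 | bis(trimethylsilyl) aryl ether corresponding to 18 (both MOM groups replaced by SiMe3) | C[Si](C)(C)Oc1cc(CO[Si](C)(C)C(C)(C)C)cc(OC)c1[C@H](CO[Si](C(C)C)(C(C)C)C(C)C)Cc1ccc(O[Si](C)(C)C)c(OC)c1 | intermediate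
20 | 5-[(TBS-oxy)methyl]-2-[(2R)-1-(4-hydroxy-3-methoxyphenyl)-3-(TIPS-oxy)propan-2-yl]-3-methoxyphenol | CC(C)(C)[Si](C)(C)OCc1cc(OC)c([C@H](CO[Si](C(C)C)(C(C)C)C(C)C)Cc2ccc(O)c(OC)c2)c(O)c1 | intermediate
21 | 4-{(2R)-2-{4-[(TBS-oxy)methyl]-2-hydroxy-6-methoxyphenyl}-3-(TIPS-oxy)propylidene}-2-methoxycyclohexa-2,5-dien-1-one (alkene geometry not defined) | CC(C)(C)[Si](C)(C)OCc1cc(OC)c([C@H](CO[Si](C(C)C)(C(C)C)C(C)C)C=C2C=CC(=O)C(OC)=C2)c(O)c1 | intermediate
22 | 4-{(2S,3R)-6-[(TBS-oxy)methyl]-4-methoxy-3-[(TIPS-oxy)methyl]-2,3-dihydro-1-benzofuran-2-yl}-2-methoxyphenol | CC(C)(C)[Si](C)(C)OCc1cc(OC)c2c(c1)O[C@H](c1ccc(O)c(OC)c1)[C@H]2CO[Si](C(C)C)(C(C)C)C(C)C | intermediate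
23 | tert-butyl{[(2S,3R)-4-methoxy-2-[3-methoxy-4-(TIPS-oxy)phenyl]-3-[(TIPS-oxy)methyl]-2,3-dihydro-1-benzofuran-6-yl]methoxy}dimethylsilane | CC(C)(C)[Si](C)(C)OCc1cc(OC)c2c(c1)O[C@H](c1ccc(O[Si](C(C)C)(C(C)C)C(C)C)c(OC)c1)[C@H]2CO[Si](C(C)C)(C(C)C)C(C)C | intermediate
24 | {(2S,3R)-4-methoxy-2-[3-methoxy-4-(TIPS-oxy)phenyl]-3-[(TIPS-oxy)methyl]-2,3-dihydro-1-benzofuran-6-yl}methanol | OCc1cc(OC)c2c(c1)O[C@H](c1ccc(O[Si](C(C)C)(C(C)C)C(C)C)c(OC)c1)[C@H]2CO[Si](C(C)C)(C(C)C)C(C)C | intermediate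
25 | (2S,3R)-6-(bromomethyl)-4-methoxy-2-[3-methoxy-4-(TIPS-oxy)phenyl]-3-[(TIPS-oxy)methyl]-2,3-dihydro-1-benzofuran | BrCc1cc(OC)c2c(c1)O[C@H](c1ccc(O[Si](C(C)C)(C(C)C)C(C)C)c(OC)c1)[C@H]2CO[Si](C(C)C)(C(C)C)C(C)C | intermediate
26 | 4-tert-butoxy-4-oxobutanoic acid | CC(C)(C)OC(=O)CCC(=O)O | starting material
27 | (4S)-4-benzyl-1,3-oxazolidin-2-one | O=C1OC[C@H](Cc2ccccc2)N1 | starting material
28 | mixed anhydride of acid 26 and 2,2-dimethylpropanoic acid | CC(C)(C)OC(=O)CCC(=O)OC(=O)C(C)(C)C | intermediate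
29 | tert-butyl 4-[(4S)-4-benzyl-2-oxo-1,3-oxazolidin-3-yl]-4-oxobutanoate | CC(C)(C)OC(=O)CCC(=O)N1C(=O)OC[C@@H]1Cc1ccccc1 | intermediate
30 | sodium (Z)-enolate of imide 29 | [Na]O/C(=C\CC(=O)OC(C)(C)C)N1C(=O)OC[C@@H]1Cc1ccccc1 | intermediate
31 | tert-butyl (3S)-4-[(4S)-4-benzyl-2-oxo-1,3-oxazolidin-3-yl]-3-[(BF)methyl]-4-oxobutanoate | CC(C)(C)OC(=O)C[C@H](Cc1cc(OC)c2c(c1)O[C@H](c1ccc(O[Si](C(C)C)(C(C)C)C(C)C)c(OC)c1)[C@H]2CO[Si](C(C)C)(C(C)C)C(C)C)C(=O)N1C(=O)OC[C@@H]1Cc1ccccc1 | intermediate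
32 | tert-butyl (3S)-3-(hydroxymethyl)-4-(BF)butanoate | CC(C)(C)OC(=O)C[C@H](Cc1cc(OC)c2c(c1)O[C@H](c1ccc(O[Si](C(C)C)(C(C)C)C(C)C)c(OC)c1)[C@H]2CO[Si](C(C)C)(C(C)C)C(C)C)CO | intermediate
33 | (4S)-4-[(BF)methyl]oxolan-2-one | O=C1C[C@H](Cc2cc(OC)c3c(c2)O[C@H](c2ccc(O[Si](C(C)C)(C(C)C)C(C)C)c(OC)c2)[C@H]3CO[Si](C(C)C)(C(C)C)C(C)C)CO1 | intermediate
34 | isovanillin (3-hydroxy-4-methoxybenzaldehyde) | COc1ccc(C=O)cc1O | starting material
35 | 4-methoxy-3-(TIPS-oxy)benzaldehyde | COc1ccc(C=O)cc1O[Si](C(C)C)(C(C)C)C(C)C | intermediate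
36 | lithium enolate of lactone 33 | [Li]OC1=C[C@H](Cc2cc(OC)c3c(c2)O[C@H](c2ccc(O[Si](C(C)C)(C(C)C)C(C)C)c(OC)c2)[C@H]3CO[Si](C(C)C)(C(C)C)C(C)C)CO1 | intermediate
37 | (3R,4S)-3-{hydroxy[4-methoxy-3-(TIPS-oxy)phenyl]methyl}-4-[(BF)methyl]oxolan-2-one, both carbinol epimers | O=C1OC[C@@H](Cc2cc(OC)c3c(c2)O[C@H](c2ccc(O[Si](C(C)C)(C(C)C)C(C)C)c(OC)c2)[C@H]3CO[Si](C(C)C)(C(C)C)C(C)C)[C@@H]1C(O)c1ccc(OC)c(O[Si](C(C)C)(C(C)C)C(C)C)c1 | intermediate
38 | (2S,3S)-2-{hydroxy[4-methoxy-3-(TIPS-oxy)phenyl]methyl}-3-[(BF)methyl]butane-1,4-diol, both carbinol epimers | OC[C@@H](Cc1cc(OC)c2c(c1)O[C@H](c1ccc(O[Si](C(C)C)(C(C)C)C(C)C)c(OC)c1)[C@H]2CO[Si](C(C)C)(C(C)C)C(C)C)[C@@H](CO)C(O)c1ccc(OC)c(O[Si](C(C)C)(C(C)C)C(C)C)c1 | intermediate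
39 | {(2R,3S,4S)-4-[(BF)methyl]-2-[4-methoxy-3-(TIPS-oxy)phenyl]oxolan-3-yl}methanol | COc1ccc([C@@H]2OC[C@@H](Cc3cc(OC)c4c(c3)O[C@H](c3ccc(O[Si](C(C)C)(C(C)C)C(C)C)c(OC)c3)[C@H]4CO[Si](C(C)C)(C(C)C)C(C)C)[C@H]2CO)cc1O[Si](C(C)C)(C(C)C)C(C)C | intermediate
40 | 4-[(2S,3R)-3-(hydroxymethyl)-6-{[(3S,4S,5R)-4-(hydroxymethyl)-5-(3-hydroxy-4-methoxyphenyl)oxolan-3-yl]methyl}-4-methoxy-2,3-dihydro-1-benzofuran-2-yl]-2-methoxyphenol | COc1ccc([C@@H]2OC[C@@H](Cc3cc(OC)c4c(c3)O[C@H](c3ccc(O)c(OC)c3)[C@H]4CO)[C@H]2CO)cc1O | target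

**Counts**

Total step count: 25. Longest linear sequence: 20 steps (steps 1–6, 10–17, 19, 20, 22–25).

**Steps most likely to fail**

1. Step 14 (anodic ring closure). The C7a' phenol may attack the ipso carbon of the phenoxonium ion (spirocyclisation) before the benzylic proton is lost. The central phenol may be oxidised in competition. The product, itself a guaiacyl phenol, may be oxidised a second time towards the benzofuran. The fallback places oxygen at C2' beforehand and closes the ring by dehydration.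
It sets out from acid 7. Acylation of oxazolidinone 27 (t-BuCOCl, Et3N, LiCl) should give the (4S)-configured arylacetyl imide F1. Its boron enolate (Bu2BOTf, i-Pr2NEt, CH2Cl2, −78 °C) should add to aldehyde 12 to give the syn-aldol adduct F2; the boron aldol uses the enolate face opposite to that of the alkylation, hence the enantiomeric auxiliary for the same C3' configuration. LiBH4 should then give the 1,3-diol F3, and i-Pr3SiCl/imidazole should silylate the primary hydroxyl to give the mono-TIPS ether F4. Me3SiOTf/2,2′-bipyridyl followed by water should free both phenols to give the benzylic alcohol bis-phenol F5. PPTS in MeCN should ionise the para-hydroxybenzylic alcohol so that the C7a' phenol closes the ring trans, whatever the carbinol configuration. The route is rejoined at 22.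

2. Step 24 (tetrahydrofuran closure). After ionisation at the carbinol carbon, the electron-rich benzofuran ring (C5' and C7' are each ortho or para to two oxygens) may capture the cation in a Friedel–Crafts closure to an aryltetralin. Repeated re-ionisation of the product may also erode the 2,3-trans selectivity. The fallback avoids any cation by fixing both oxygen-bearing centres early and closing the ring at a primary carbon.
It sets out from acid 26 and oxazolidinone 8, which should give the (4R)-configured succinate imide F6. A Bu2BOTf/i-Pr2NEt syn-aldol with aldehyde 35 should give the β-hydroxy imide F7, and CF3CO2H should lactonise it to the trans-lactone imide F8. NaBH4 in THF/H2O should remove the auxiliary reductively to give the hydroxymethyl lactone F9, and i-Pr3SiCl/imidazole should give the TIPS-protected lactone F10. Its lithium enolate (LiN(SiMe3)2, THF, −78 °C) should be alkylated by bromide 25 anti to the C4 substituent to give the trans-benzylated lactone F11. Re-enolisation with LiN(i-Pr)2 and protonation at −78 °C by 2,6-di-tert-butylphenol from the face anti to the C4 substituent should give the cis-benzylated lactone F12. LiAlH4 should give the 1,4-diol F13. Mitsunobu cyclodehydration (PPh3, DIAD) should activate the primary hydroxyl only and close the ring with retention at the benzylic carbon, giving the tetrakis-TIPS tetrahydrofuran F14. Bu4NF/AcOH then rejoins the route at 40.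

3. Step 13 (phenol unmasking). Cleavage of the hindered C7a' MOM ether may stall, or the silyl triflate may exchange or remove the benzylic TBS ether. The fallback gives up selectivity in the acid step and restores it with base.
It sets out from 18. HCl in MeOH/THF (0 °C to rt) should remove both MOM groups and the TBS group while the TIPS ether, the slowest to hydrolyse, remains, giving the phenolic triol F15. t-BuMe2SiCl/imidazole (excess) should silylate all three hydroxyls to give the tris-TBS ether F16. K2CO3 in MeOH should then cleave only the two aryl silyl ethers, rejoining the route at 20.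

**Further compounds**

F1 | step 14 | (4S)-4-benzyl-3-({4-[(TBS-oxy)methyl]-2-methoxy-6-(methoxymethoxy)phenyl}acetyl)-1,3-oxazolidin-2-one | O=C(Cc1c(OC)cc(CO[Si](C)(C)C(C)(C)C)cc1OCOC)N1C(=O)OC[C@@H]1Cc1ccccc1
F2 | step 14 | (4S)-4-benzyl-3-[(2S,3S)-2-{4-[(TBS-oxy)methyl]-2-methoxy-6-(methoxymethoxy)phenyl}-3-hydroxy-3-[3-methoxy-4-(methoxymethoxy)phenyl]propanoyl]-1,3-oxazolidin-2-one | COCOc1cc(CO[Si](C)(C)C(C)(C)C)cc(OC)c1[C@H](C(=O)N1C(=O)OC[C@@H]1Cc1ccccc1)[C@H](O)c1ccc(OCOC)c(OC)c1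
F3 | step 14 | (1S,2R)-2-{4-[(TBS-oxy)methyl]-2-methoxy-6-(methoxymethoxy)phenyl}-1-[3-methoxy-4-(methoxymethoxy)phenyl]propane-1,3-diol | COCOc1cc(CO[Si](C)(C)C(C)(C)C)cc(OC)c1[C@H](CO)[C@H](O)c1ccc(OCOC)c(OC)c1
F4 | step 14 | (1S,2R)-2-{4-[(TBS-oxy)methyl]-2-methoxy-6-(methoxymethoxy)phenyl}-1-[3-methoxy-4-(methoxymethoxy)phenyl]-3-(TIPS-oxy)propan-1-ol | COCOc1cc(CO[Si](C)(C)C(C)(C)C)cc(OC)c1[C@H](CO[Si](C(C)C)(C(C)C)C(C)C)[C@H](O)c1ccc(OCOC)c(OC)c1
F5 | step 14 | (1S,2R)-2-{4-[(TBS-oxy)methyl]-2-hydroxy-6-methoxyphenyl}-1-(4-hydroxy-3-methoxyphenyl)-3-(TIPS-oxy)propan-1-ol | CC(C)(C)[Si](C)(C)OCc1cc(OC)c([C@H](CO[Si](C(C)C)(C(C)C)C(C)C)[C@H](O)c2ccc(O)c(OC)c2)c(O)c1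
F6 | step 24 | tert-butyl 4-[(4R)-4-benzyl-2-oxo-1,3-oxazolidin-3-yl]-4-oxobutanoate | CC(C)(C)OC(=O)CCC(=O)N1C(=O)OC[C@H]1Cc1ccccc1
F7 | step 24 | tert-butyl (3R,4R)-3-{[(4R)-4-benzyl-2-oxo-1,3-oxazolidin-3-yl]carbonyl}-4-hydroxy-4-[4-methoxy-3-(TIPS-oxy)phenyl]butanoate | CC(C)(C)OC(=O)C[C@@H](C(=O)N1C(=O)OC[C@H]1Cc1ccccc1)[C@@H](O)c1ccc(OC)c(O[Si](C(C)C)(C(C)C)C(C)C)c1
F8 | step 24 | (4R)-4-benzyl-3-({(2R,3R)-2-[4-methoxy-3-(TIPS-oxy)phenyl]-5-oxooxolan-3-yl}carbonyl)-1,3-oxazolidin-2-one | O=C1C[C@@H](C(=O)N2C(=O)OC[C@H]2Cc2ccccc2)[C@H](c2ccc(OC)c(O[Si](C(C)C)(C(C)C)C(C)C)c2)O1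
F9 | step 24 | (4S,5R)-4-(hydroxymethyl)-5-[4-methoxy-3-(TIPS-oxy)phenyl]oxolan-2-one | O=C1C[C@@H](CO)[C@H](c2ccc(OC)c(O[Si](C(C)C)(C(C)C)C(C)C)c2)O1
F10 | step 24 | (4S,5R)-5-[4-methoxy-3-(TIPS-oxy)phenyl]-4-[(TIPS-oxy)methyl]oxolan-2-one | O=C1C[C@@H](CO[Si](C(C)C)(C(C)C)C(C)C)[C@H](c2ccc(OC)c(O[Si](C(C)C)(C(C)C)C(C)C)c2)O1
F11 | step 24 | (3R,4S,5R)-3-[(BF)methyl]-5-[4-methoxy-3-(TIPS-oxy)phenyl]-4-[(TIPS-oxy)methyl]oxolan-2-one | O=C1[C@H](Cc2cc(OC)c3c(c2)O[C@H](c2ccc(O[Si](C(C)C)(C(C)C)C(C)C)c(OC)c2)[C@H]3CO[Si](C(C)C)(C(C)C)C(C)C)[C@@H](CO[Si](C(C)C)(C(C)C)C(C)C)[C@H](c2ccc(OC)c(O[Si](C(C)C)(C(C)C)C(C)C)c2)O1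
F12 | step 24 | (3S,4S,5R)-3-[(BF)methyl]-5-[4-methoxy-3-(TIPS-oxy)phenyl]-4-[(TIPS-oxy)methyl]oxolan-2-one | O=C1[C@@H](Cc2cc(OC)c3c(c2)O[C@H](c2ccc(O[Si](C(C)C)(C(C)C)C(C)C)c(OC)c2)[C@H]3CO[Si](C(C)C)(C(C)C)C(C)C)[C@@H](CO[Si](C(C)C)(C(C)C)C(C)C)[C@H](c2ccc(OC)c(O[Si](C(C)C)(C(C)C)C(C)C)c2)O1
F13 | step 24 | (1R,2S,3S)-3-[(BF)methyl]-1-[4-methoxy-3-(TIPS-oxy)phenyl]-2-[(TIPS-oxy)methyl]butane-1,4-diol | OC[C@@H](Cc1cc(OC)c2c(c1)O[C@H](c1ccc(O[Si](C(C)C)(C(C)C)C(C)C)c(OC)c1)[C@H]2CO[Si](C(C)C)(C(C)C)C(C)C)[C@@H](CO[Si](C(C)C)(C(C)C)C(C)C)[C@@H](O)c1ccc(OC)c(O[Si](C(C)C)(C(C)C)C(C)C)c1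
F14 | step 24 | (2R,3S,4S)-4-[(BF)methyl]-2-[4-methoxy-3-(TIPS-oxy)phenyl]-3-[(TIPS-oxy)methyl]oxolane | COc1ccc([C@@H]2OC[C@@H](Cc3cc(OC)c4c(c3)O[C@H](c3ccc(O[Si](C(C)C)(C(C)C)C(C)C)c(OC)c3)[C@H]4CO[Si](C(C)C)(C(C)C)C(C)C)[C@H]2CO[Si](C(C)C)(C(C)C)C(C)C)cc1O[Si](C(C)C)(C(C)C)C(C)C
F15 | step 13 | 5-(hydroxymethyl)-2-[(2R)-1-(4-hydroxy-3-methoxyphenyl)-3-(TIPS-oxy)propan-2-yl]-3-methoxyphenol | OCc1cc(OC)c([C@H](CO[Si](C(C)C)(C(C)C)C(C)C)Cc2ccc(O)c(OC)c2)c(O)c1
F16 | step 13 | tris-TBS ether of F15 (both phenols and the benzylic alcohol silylated) | CC(C)(C)[Si](C)(C)OCc1cc(OC)c([C@H](CO[Si](C(C)C)(C(C)C)C(C)C)Cc2ccc(O[Si](C)(C)C(C)(C)C)c(OC)c2)c(O[Si](C)(C)C(C)(C)C)c1
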